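**Plan** (macrolide numbering: C1 = lactone carbonyl, round the ring to C13 = ethyl-bearing carbinol carbon)
1. Cuts: C2–C3 (aldol of a C13 propanoate onto a C3 aldehyde, then oxidation); C6=C7 (Horner–Wittig enol-ether olefination of a C7 aldehyde with a C3–C6 α-methoxy phosphine oxide); then C8–CH3 and C9–C10 in one operation (allyl alcohol, Al(CH3)3 and a C10–C13 2-bromodiene).
2. Feature used: in the 14-membered lactone the methyl-bearing stereocentre C8 is one methylene (C9) away from C10, the sp2 carbon of the exocyclic-methylene diene C10(=CH2)–C11=C12. That 2-methylalkyl-to-alkenyl pattern is what methylalumination of a terminal alkene followed by alkenylation of the new primary carbon–metal bond delivers.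
3. Forward: bromodiene → three-component coupling to C7–C13 → C13 propanoate and C7 aldehyde → enol-ether union with the C3–C6 piece → C3 aldehyde → macro-aldol closes the only ring → oxidation and desilylation.
4. Stereochemistry: C13 by Noyori transfer hydrogenation; 11Z by anti-carbomagnesiation; C8 by the chiral zirconocene, upgraded by lipase; C4 by Sharpless epoxidation; 6E by syn-elimination of a separated Horner–Wittig adduct; C2 by equilibration between its two carbonyl groups.

Key step: step 8

Remark: (−)-(NMI)2ZrCl2 is taken to be the antipode that gives the (2R)-alane (the one giving (R)-3-iodo-2-methylpropan-1-ol on iodinolysis); if a trial iodinolysis shows the opposite sense, the (+)-antipode is used.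
Remark: lipase PS is taken to acylate the (2S)-2-methyl primary alcohol faster than its C8 epimer, as is usual for 2-methyl primary alcohols with an sp2 group on the other branch.
Remark: the (2R) configuration at C2 is taken to be the more stable one and to be reached by enolisation of the β-keto lactone.

**Route**

Step 1
Reactants: 1 ethynyl(trimethyl)silane; 2 N-methoxy-N-methylpropanamide
Product: 4 1-(trimethylsilyl)pent-1-yn-3-one, via lithium acetylide 3 (not isolated)
Conditions: n-BuLi, THF, −78 °C; then 2, −78 → 0 °C; H2O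
Reagents that add atoms: none
Why: Acylation of a lithium acetylide by a Weinreb amide stops at the ketone because the chelated tetrahedral adduct survives until work-up.

Step 2
Reactants: 4 1-(trimethylsilyl)pent-1-yn-3-one
Product: 5 (3S)-1-(trimethylsilyl)pent-1-yn-3-ol
Conditions: Ru[(S,S)-TsNCH(Ph)CH(Ph)NH](p-cymene) (1 mol %), i-PrOH, rt
Reagents that add atoms: none
Why: Noyori asymmetric transfer hydrogenation of an alkynyl ketone, in which the (S,S)-ligand treats the alkynyl group like the aryl group of an aryl ketone and delivers hydride to the face that gives the (S)-carbinol, the future C13.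

Step 3
Reactants: 5 (3S)-1-(trimethylsilyl)pent-1-yn-3-ol
Product: 6 (3S)-pent-1-yn-3-ol
Conditions: K2CO3 (cat.), MeOH, rt
Reagents that add atoms: none
Why: Base-catalysed methanolysis of the alkynyl C–Si bond (protodesilylation) does not touch the carbinol centre.

Step 4
Reactants: 6 (3S)-pent-1-yn-3-ol
Product: 8 (1Z,3S)-1-iodo-2-methylpent-1-en-3-ol, via alkenylmagnesium chelate 7 (not isolated)
Conditions: MeMgBr (3 equiv), CuI (10 mol %), THF, −20 °C → rt; then I2, −78 → 0 °C; H2O
Reagents that add atoms: methylmagnesium bromide, C[Mg]Br; iodine, II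
Why: Copper-catalysed anti-carbomagnesiation of the propargylic alkoxide puts CH3 on the carbon next to the carbinol and magnesium on the terminus in a five-membered chelate, and iodinolysis with retention gives the Z-iodide that fixes the C11=C12 geometry.

Step 5
Reactants: 8 (1Z,3S)-1-iodo-2-methylpent-1-en-3-ol
Product: 9 tert-butyl{[(1Z,3S)-1-iodo-2-methylpent-1-en-3-yl]oxy}dimethylsilane
Conditions: t-BuMe2SiCl, imidazole, DMF, rt
Reagents that add atoms: tert-butyl(chloro)dimethylsilane, CC(C)(C)[Si](C)(C)Cl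
Why: Standard imidazole-promoted silylation protects the C13 hydroxyl against the organometallic steps that follow.

Step 6
Reactants: 9 tert-butyl{[(1Z,3S)-1-iodo-2-methylpent-1-en-3-yl]oxy}dimethylsilane
Product: 10 tert-butyl(dimethyl){[(3Z,5S)-4-methylhept-3-en-1-yn-5-yl]oxy}silane
Conditions: HC≡CMgBr, ZnBr2, THF, 0 °C; then 9, Pd(PPh3)4 (5 mol %), rt
Reagents that add atoms: ethynylmagnesium bromide, C#C[Mg]Br
Why: Negishi coupling of ethynylzinc bromide with an alkenyl iodide proceeds with retention at the sp2 carbon and gives the terminal Z-enyne directly.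

Step 7
Reactants: 10 tert-butyl(dimethyl){[(3Z,5S)-4-methylhept-3-en-1-yn-5-yl]oxy}silane
Product: 12 tert-butyl{[(3Z,5S)-2-bromo-4-methylhepta-1,3-dien-5-yl]oxy}dimethylsilane, via bromoalkenylborane 11 (not isolated)
Conditions: B-bromo-9-borabicyclo[3.3.1]nonane, CH2Cl2, 0 °C; then AcOH, 0 °C → rt
Reagents that add atoms: B-bromo-9-borabicyclo[3.3.1]nonane, BrB1C2CCCC1CCC2
Why: syn-Bromoboration of the terminal alkyne places bromine on the internal carbon and protonolysis of the alkenyl C–B bond by acetic acid with retention leaves the 2-bromo-1,3-diene, the trisubstituted alkene and the silyl ether being expected to stay intact at 0 °C.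

Step 8
Reactants: 13 prop-2-en-1-ol (allyl alcohol); 14 trimethylaluminium; 12 tert-butyl{[(3Z,5S)-2-bromo-4-methylhepta-1,3-dien-5-yl]oxy}dimethylsilane
Product: 17 (2S,5Z,7S)-7-{[tert-butyl(dimethyl)silyl]oxy}-2,6-dimethyl-4-methylidenenon-5-en-1-ol, via alkylalane 15 (not isolated), via alkylzinc triflate 16 (not isolated)
Conditions: 13 (2.5 equiv), Me3Al (3 equiv per 13), (−)-(NMI)2ZrCl2 [bis(1-neomenthylindenyl)zirconium dichloride] (5 mol %), (MeAlO)n, CH2Cl2, 0 °C → rt; evaporate volatiles; Zn(OTf)2, DMF, 70 °C; then 12 (1 equiv), PdCl2(DPEphos) (5 mol %), i-Bu2AlH (10 mol %), rt; aq. NH4Cl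
Reagents that add atoms: none
Why: Me3Al first turns allyl alcohol into its dimethylaluminium alkoxide, the cationic methylzirconocene formed from (NMI)2ZrCl2 adds CH3–Zr syn across the terminal alkene with CH3 on the internal carbon, and Zr-to-Al exchange gives the primary alane 15; Zn(OTf)2 in DMF moves the C9–metal bond to zinc (16), and zerovalent palladium, formed from divalent PdCl2(DPEphos) and i-Bu2AlH, inserts into the C10–Br bond of 12, transmetalates and reductively eliminates to make C9–C10. The closest known reaction type is the zirconium-catalysed asymmetric carboalumination of terminal alkenes run in one flask with zinc- and palladium-mediated (Negishi) alkenylation of the resulting 2-methylalkylalane. No ring is closed. The new stereocentre C8 is set by enantioface selection of the chiral neomenthylindenyl ligands on the alkene, C13 is carried through unchanged, and the minor C8 epimer is removed in step 9. The step needs carbometalation of the monosubstituted alkene only and coupling with retention of the diene geometry: 12 is added after the excess Me3Al has been evaporated and the solvent changed to DMF, so its 1,1-disubstituted and trisubstituted alkenes never meet an active carbometalation system, and oxidative addition and reductive elimination at sp2 carbon keep the 11Z geometry. The wide-bite-angle DPEphos ligand should suppress β-hydride elimination from the β-branched alkylpalladium.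

Step 9
Reactants: 17 (2S,5Z,7S)-7-{[tert-butyl(dimethyl)silyl]oxy}-2,6-dimethyl-4-methylidenenon-5-en-1-ol
Product: 18 (2S,5Z,7S)-7-{[tert-butyl(dimethyl)silyl]oxy}-2,6-dimethyl-4-methylidenenon-5-en-1-yl acetate
Conditions: Amano lipase PS, vinyl acetate, t-BuOMe, rt, stopped short of full conversion
Reagents that add atoms: vinyl acetate, C=COC(C)=O
Why: Lipase-catalysed transesterification of a 2-methyl-branched primary alcohol discriminates at the β-stereocentre, so the (2S)-epimer should be acetylated ahead of the minor (2R)-epimer left from step 8, and the acetate also serves as the C7 protecting group.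

Step 10
Reactants: 18 (2S,5Z,7S)-7-{[tert-butyl(dimethyl)silyl]oxy}-2,6-dimethyl-4-methylidenenon-5-en-1-yl acetate
Product: 19 (2S,5Z,7S)-7-hydroxy-2,6-dimethyl-4-methylidenenon-5-en-1-yl acetate
Conditions: Bu4NF, AcOH (1:1), THF, 40 °C
Reagents that add atoms: none
Why: Fluoride cleaves the hindered secondary silyl ether while buffering with acetic acid keeps the primary acetate intact, and no acid-labile group is present yet.

Step 11
Reactants: 19 (2S,5Z,7S)-7-hydroxy-2,6-dimethyl-4-methylidenenon-5-en-1-yl acetate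
Product: 20 (3S,4Z,8S)-9-acetoxy-4,8-dimethyl-6-methylidenenon-4-en-3-yl propanoate
Conditions: (EtCO)2O, Et3N, 4-(dimethylamino)pyridine (cat.), CH2Cl2, rt
Reagents that add atoms: propanoic anhydride, CCC(=O)OC(=O)CC
Why: Nucleophile-catalysed acylation puts C1–C2 with the C2 methyl on the C13 oxygen before any fluoride- or acid-sensitive group of the western half is in the molecule.

Step 12
Reactants: 20 (3S,4Z,8S)-9-acetoxy-4,8-dimethyl-6-methylidenenon-4-en-3-yl propanoate
Product: 21 (3S,4Z,8S)-9-hydroxy-4,8-dimethyl-6-methylidenenon-4-en-3-yl propanoate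
Conditions: Amano lipase PS, pH 7 buffer (Na2HPO4/NaH2PO4), acetone, rt
Reagents that add atoms: none
Why: Lipase-catalysed hydrolysis accepts the unhindered primary acetate but not the secondary propanoate flanked by ethyl and a trisubstituted alkene, and it again favours the (8S)-configured ester.

Step 13
Reactants: 21 (3S,4Z,8S)-9-hydroxy-4,8-dimethyl-6-methylidenenon-4-en-3-yl propanoate
Product: 22 (3S,4Z,8S)-4,8-dimethyl-6-methylidene-9-oxonon-4-en-3-yl propanoate
Conditions: Dess–Martin periodinane, pyridine, CH2Cl2, 0 °C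
Reagents that add atoms: none
Why: Dess–Martin oxidation gives the α-methyl aldehyde under near-neutral conditions that should not epimerise C8, and the aldehyde is used at once.

Step 14
Reactants: 23 2-methylidenepropane-1,3-diol
Product: 24 2-{[tert-butyl(diphenyl)silyl]oxymethyl}prop-2-en-1-ol
Conditions: NaH (1 equiv), THF, 0 °C; then t-BuPh2SiCl (1 equiv)
Reagents that add atoms: tert-butyl(chloro)diphenylsilane, CC(C)(C)[Si](Cl)(c1ccccc1)c1ccccc1
Why: Monosilylation of a symmetrical diol through its sparingly soluble monosodium alkoxide gives the mono-ether selectively.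

Step 15
Reactants: 24 2-{[tert-butyl(diphenyl)silyl]oxymethyl}prop-2-en-1-ol
Product: 25 [(2R)-2-{[tert-butyl(diphenyl)silyl]oxymethyl}oxiran-2-yl]methanol
Conditions: Ti(OiPr)4 (10 mol %), D-(−)-diethyl tartrate (12 mol %), t-BuOOH, 4 Å molecular sieves, CH2Cl2, −20 °C
Reagents that add atoms: tert-butyl hydroperoxide, CC(C)(C)OO
Why: Sharpless asymmetric epoxidation, in which the titanium-bound allylic alkoxide and the D-tartrate ligand direct oxygen to the face that gives the (R)-epoxide; this defines C4, the free hydroxymethyl arm becoming C3 and the silyloxymethyl arm the C4 hydroxymethyl group.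

Step 16
Reactants: 25 [(2R)-2-{[tert-butyl(diphenyl)silyl]oxymethyl}oxiran-2-yl]methanol
Product: 26 tert-butyl(diphenyl){[(2S)-2-{[(triethylsilyl)oxy]methyl}oxiran-2-yl]methoxy}silane
Conditions: Et3SiCl, imidazole, CH2Cl2, 0 °C
Reagents that add atoms: chlorotriethylsilane, CC[Si](Cl)(CC)CC
Why: Silylation blocks the free arm with a group that can later be removed ahead of the other two silyl ethers and prevents Payne rearrangement in the next step.

Step 17
Reactants: 26 tert-butyl(diphenyl){[(2S)-2-{[(triethylsilyl)oxy]methyl}oxiran-2-yl]methoxy}silane; 27 (methoxymethyl)diphenylphosphine oxide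
Product: 29 (2S)-1-{[tert-butyl(diphenyl)silyl]oxy}-4-(diphenylphosphoryl)-4-methoxy-2-{[(triethylsilyl)oxy]methyl}butan-2-ol (both epimers at the phosphorus-bearing carbon), via lithiated phosphine oxide 28 (not isolated)
Conditions: 27, LiN(i-Pr)2, THF, −78 °C; then 26, BF3·OEt2, −78 °C; H2O
Reagents that add atoms: none
Why: Ring opening of an epoxide by an α-lithiated diphenylphosphine oxide at the unsubstituted CH2 (SN2, assisted by BF3) forms C5–C6 without touching the quaternary C4, and the mixed configuration at C6 does not matter because that carbon is deprotonated again in step 19.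

Step 18
Reactants: 29 (2S)-1-{[tert-butyl(diphenyl)silyl]oxy}-4-(diphenylphosphoryl)-4-methoxy-2-{[(triethylsilyl)oxy]methyl}butan-2-ol
Product: 30 C3–C6 phosphine oxide, the O-triethylsilyl ether of 29
Conditions: Et3SiOTf, 2,6-lutidine, CH2Cl2, −78 → 0 °C
Reagents that add atoms: triethylsilyl trifluoromethanesulfonate, CC[Si](CC)(CC)OS(=O)(=O)C(F)(F)F
Why: Silyl triflate with a hindered pyridine base silylates the tertiary alcohol, which would otherwise consume base and interfere in the olefination.

Step 19
Reactants: 30 C3–C6 phosphine oxide; 22 (3S,4Z,8S)-4,8-dimethyl-6-methylidene-9-oxonon-4-en-3-yl propanoate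
Product: 32 C3–C13 β-hydroxy phosphine oxide of (6R,7S) configuration (kept together with its 6S,7R companion), via lithiated phosphine oxide 31 (not isolated)
Conditions: 30, LiN(i-Pr)2, THF, −78 °C; then 22, −78 °C; H2O; chromatographic separation of the diastereomers
Reagents that add atoms: none
Why: First stage of a Horner–Wittig olefination: the α-lithio α-methoxy phosphine oxide adds to the aldehyde (the hindered propanoate not competing at −78 °C) to give stable β-hydroxy phosphine oxides whose C6/C7 relative configuration decides the alkene geometry, so the adducts are separated and the (6R,7S)/(6S,7R) pair is taken on.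

Step 20
Reactants: 32 C3–C13 β-hydroxy phosphine oxide
Product: 33 C3–C13 (6E)-methyl enol ether: C3 and C4 triethylsilyl ethers, C4-CH2 tert-butyldiphenylsilyl ether, C13 propanoate
Conditions: KN(SiMe3)2 (1.05 equiv), THF, −78 → 0 °C
Reagents that add atoms: none
Why: Second stage of the Horner–Wittig reaction: the potassium alkoxide attacks phosphorus and diphenylphosphinate leaves by stereospecific syn-elimination, which for this relative configuration places C5 and C8 cis and so gives the (6E)-enol ether.

Step 21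
Reactants: 33 C3–C13 (6E)-methyl enol ether
Product: 34 C3 primary alcohol of 33
Conditions: Bu4NF, AcOH (1:1), THF, −20 → 0 °C
Reagents that add atoms: none
Why: Buffered fluoride cleaves a primary triethylsilyl ether much faster than the tertiary triethylsilyl and the tert-butyldiphenylsilyl ethers, and the near-neutral medium spares the enol ether and the ester.

Step 22
Reactants: 34 C3 primary alcohol
Product: 35 C3 aldehyde bearing the C13 propanoate
Conditions: SO3·pyridine, DMSO, i-Pr2NEt, CH2Cl2, 0 °C
Reagents that add atoms: none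
Why: Parikh–Doering oxidation is free of acid, so the enol ether survives, and the aldehyde formed has no α-hydrogen and cannot enolise.

Step 23
Reactants: 35 C3 aldehyde bearing the C13 propanoate
Product: 36 14-membered 3-hydroxy lactone (mixture at C2 and C3)
Conditions: KN(SiMe3)2 (1.5 equiv), THF (about 1 mM), −78 °C; then AcOH, −78 °C
Reagents that add atoms: none
Why: Intramolecular aldol addition of the propanoate potassium enolate (C2) to the non-enolisable C3 aldehyde closes the 14-membered ring under high dilution, and the configurations formed at C2 and C3 do not matter because C3 is oxidised next and C2 is epimerisable.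

Step 24
Reactants: 36 14-membered 3-hydroxy lactone
Product: 37 (2R,4R,6E,8S,11Z,13S)-3-oxo lactone, C4-O-triethylsilyl and C4-CH2O-tert-butyldiphenylsilyl ether of the target
Conditions: Dess–Martin periodinane, pyridine, CH2Cl2, 0 °C → rt
Reagents that add atoms: none
Why: Dess–Martin oxidation of the β-hydroxy lactone gives the β-keto lactone, after which C2 lies between two carbonyl groups and should settle by enolisation as the (2R) epimer.

Step 25
Reactants: 37 bis-silyl ether of the target
Product: 38 (3R,5R,7E,9S,12Z,14S)-14-ethyl-5-hydroxy-5-(hydroxymethyl)-7-methoxy-3,9,13-trimethyl-11-methylidene-1-oxacyclotetradeca-7,12-diene-2,4-dione (CNP0325854.3)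
Conditions: Bu4NF, AcOH (1:1), THF, 0 °C → rt
Reagents that add atoms: none
Why: Buffered fluoride removes the tert-butyldiphenylsilyl ether and the tertiary triethylsilyl ether next to the ketone without acid, so the methyl enol ether, the β-keto lactone and the α-ketol are retained.

**Compound list**

1 | ethynyl(trimethyl)silane | C#C[Si](C)(C)C | starting material
2 | N-methoxy-N-methylpropanamide | CCC(=O)N(C)OC | starting material
3 | lithium (trimethylsilyl)acetylide | [Li]C#C[Si](C)(C)C | intermediate
4 | 1-(trimethylsilyl)pent-1-yn-3-one | CCC(=O)C#C[Si](C)(C)C | intermediate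
5 | (3S)-1-(trimethylsilyl)pent-1-yn-3-ol | CC[C@H](O)C#C[Si](C)(C)C | intermediate
6 | (3S)-pent-1-yn-3-ol | CC[C@H](O)C#C | intermediate
7 | (5S)-5-ethyl-4-methyl-2,5-dihydro-1,2-oxamagnesole (cyclic alkenylmagnesium alkoxide) | CC[C@@H]1O[Mg]C=C1C | intermediate
8 | (1Z,3S)-1-iodo-2-methylpent-1-en-3-ol | I/C=C(/C)[C@H](CC)O | intermediate
9 | tert-butyl{[(1Z,3S)-1-iodo-2-methylpent-1-en-3-yl]oxy}dimethylsilane | I/C=C(/C)[C@H](CC)O[Si](C)(C)C(C)(C)C | intermediate
10 | tert-butyl(dimethyl){[(3Z,5S)-4-methylhept-3-en-1-yn-5-yl]oxy}silane | C#C/C=C(/C)[C@H](CC)O[Si](C)(C)C(C)(C)C | intermediate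
11 | 9-[(1Z,3Z,5S)-2-bromo-5-{[tert-butyl(dimethyl)silyl]oxy}-4-methylhepta-1,3-dien-1-yl]-9-borabicyclo[3.3.1]nonane | Br/C(=C\B1C2CCCC1CCC2)/C=C(/C)[C@H](CC)O[Si](C)(C)C(C)(C)C | intermediate
12 | tert-butyl{[(3Z,5S)-2-bromo-4-methylhepta-1,3-dien-5-yl]oxy}dimethylsilane (C10–C13 bromodiene) | C=C(Br)/C=C(/C)[C@H](CC)O[Si](C)(C)C(C)(C)C | intermediate
13 | prop-2-en-1-ol (allyl alcohol) | C=CCO | starting material
14 | trimethylaluminium | C[Al](C)C | starting material
15 | [(2R)-3-(dimethylalumanyl)-2-methylpropoxy]dimethylalumane | C[Al](C)C[C@H](C)CO[Al](C)C | intermediate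
16 | [(2R)-3-(dimethylalumanyloxy)-2-methylpropyl]zinc trifluoromethanesulfonate | FC(F)(F)S(=O)(=O)O[Zn]C[C@H](C)CO[Al](C)C | intermediate
17 | (2S,5Z,7S)-7-{[tert-butyl(dimethyl)silyl]oxy}-2,6-dimethyl-4-methylidenenon-5-en-1-ol (C7–C13 dienyl alcohol) | OC[C@@H](C)CC(=C)/C=C(/C)[C@H](CC)O[Si](C)(C)C(C)(C)C | intermediate
18 | (2S,5Z,7S)-7-{[tert-butyl(dimethyl)silyl]oxy}-2,6-dimethyl-4-methylidenenon-5-en-1-yl acetate | CC(=O)OC[C@@H](C)CC(=C)/C=C(/C)[C@H](CC)O[Si](C)(C)C(C)(C)C | intermediate
19 | (2S,5Z,7S)-7-hydroxy-2,6-dimethyl-4-methylidenenon-5-en-1-yl acetate | CC(=O)OC[C@@H](C)CC(=C)/C=C(/C)[C@H](CC)O | intermediate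
20 | (3S,4Z,8S)-9-acetoxy-4,8-dimethyl-6-methylidenenon-4-en-3-yl propanoate | CC(=O)OC[C@@H](C)CC(=C)/C=C(/C)[C@H](CC)OC(=O)CC | intermediate
21 | (3S,4Z,8S)-9-hydroxy-4,8-dimethyl-6-methylidenenon-4-en-3-yl propanoate | OC[C@@H](C)CC(=C)/C=C(/C)[C@H](CC)OC(=O)CC | intermediate
22 | (3S,4Z,8S)-4,8-dimethyl-6-methylidene-9-oxonon-4-en-3-yl propanoate (C7 aldehyde) | O=C[C@@H](C)CC(=C)/C=C(/C)[C@H](CC)OC(=O)CC | intermediate
23 | 2-methylidenepropane-1,3-diol | C=C(CO)CO | starting material
24 | 2-{[tert-butyl(diphenyl)silyl]oxymethyl}prop-2-en-1-ol | C=C(CO)CO[Si](c1ccccc1)(c1ccccc1)C(C)(C)C | intermediate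
25 | [(2R)-2-{[tert-butyl(diphenyl)silyl]oxymethyl}oxiran-2-yl]methanol | OC[C@]1(CO[Si](c2ccccc2)(c2ccccc2)C(C)(C)C)CO1 | intermediate
26 | tert-butyl(diphenyl){[(2S)-2-{[(triethylsilyl)oxy]methyl}oxiran-2-yl]methoxy}silane | CC[Si](CC)(CC)OC[C@]1(CO[Si](c2ccccc2)(c2ccccc2)C(C)(C)C)CO1 | intermediate
27 | (methoxymethyl)diphenylphosphine oxide | COCP(=O)(c1ccccc1)c1ccccc1 | starting material
28 | [lithio(methoxy)methyl]diphenylphosphine oxide | [Li]C(OC)P(=O)(c1ccccc1)c1ccccc1 | intermediate
29 | (2S)-1-{[tert-butyl(diphenyl)silyl]oxy}-4-(diphenylphosphoryl)-4-methoxy-2-{[(triethylsilyl)oxy]methyl}butan-2-ol (both epimers at the phosphorus-bearing carbon, C6) | CC[Si](CC)(CC)OC[C@](O)(CO[Si](c1ccccc1)(c1ccccc1)C(C)(C)C)CC(OC)P(=O)(c1ccccc1)c1ccccc1 | intermediate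
30 | C3–C6 phosphine oxide: (4S)-C4 triethylsilyl ether of 29 (both C6 epimers) | CC[Si](CC)(CC)OC[C@](O[Si](CC)(CC)CC)(CO[Si](c1ccccc1)(c1ccccc1)C(C)(C)C)CC(OC)P(=O)(c1ccccc1)c1ccccc1 | intermediate
31 | C6-lithio derivative of 30 | CC[Si](CC)(CC)OC[C@](O[Si](CC)(CC)CC)(CO[Si](c1ccccc1)(c1ccccc1)C(C)(C)C)CC([Li])(OC)P(=O)(c1ccccc1)c1ccccc1 | intermediate
32 | C3–C13 β-hydroxy phosphine oxide, (4S,6R,7S,8S,11Z,13S) in macrolide numbering: C6 bears OCH3 and P(O)Ph2, C7 bears OH (drawn isomer; its 6S,7R companion converges on the same enol ether) | CC[Si](CC)(CC)OC[C@](O[Si](CC)(CC)CC)(CO[Si](c1ccccc1)(c1ccccc1)C(C)(C)C)C[C@@](OC)(P(=O)(c1ccccc1)c1ccccc1)[C@@H](O)[C@@H](C)CC(=C)/C=C(/C)[C@H](CC)OC(=O)CC | intermediate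
33 | C3–C13 enol ether, (4S,6E,8S,11Z,13S): C3 OSiEt3, C4 OSiEt3, C4-CH2OSiPh2t-Bu, C6 OCH3, C13 propanoate | CC[Si](CC)(CC)OC[C@](O[Si](CC)(CC)CC)(CO[Si](c1ccccc1)(c1ccccc1)C(C)(C)C)C/C(OC)=C\[C@@H](C)CC(=C)/C=C(/C)[C@H](CC)OC(=O)CC | intermediate
34 | C3 primary alcohol of 33, (4S,6E,8S,11Z,13S) | OC[C@](O[Si](CC)(CC)CC)(CO[Si](c1ccccc1)(c1ccccc1)C(C)(C)C)C/C(OC)=C\[C@@H](C)CC(=C)/C=C(/C)[C@H](CC)OC(=O)CC | intermediate
35 | C3 aldehyde, (4R,6E,8S,11Z,13S), with C13 propanoate | O=C[C@](O[Si](CC)(CC)CC)(CO[Si](c1ccccc1)(c1ccccc1)C(C)(C)C)C/C(OC)=C\[C@@H](C)CC(=C)/C=C(/C)[C@H](CC)OC(=O)CC | intermediate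
36 | 14-membered 3-hydroxy lactone, (4R,6E,8S,11Z,13S), C2 and C3 as mixtures, silyl ethers as in 35 | C=C1/C=C(/C)[C@H](CC)OC(=O)C(C)C(O)[C@](O[Si](CC)(CC)CC)(CO[Si](c2ccccc2)(c2ccccc2)C(C)(C)C)C/C(OC)=C\[C@@H](C)C1 | intermediate
37 | (2R,4R,6E,8S,11Z,13S)-3-oxo lactone, C4-O-triethylsilyl and C4-CH2O-tert-butyldiphenylsilyl ether of the target | C=C1/C=C(/C)[C@H](CC)OC(=O)[C@H](C)C(=O)[C@](O[Si](CC)(CC)CC)(CO[Si](c2ccccc2)(c2ccccc2)C(C)(C)C)C/C(OC)=C\[C@@H](C)C1 | intermediate
38 | (3R,5R,7E,9S,12Z,14S)-14-ethyl-5-hydroxy-5-(hydroxymethyl)-7-methoxy-3,9,13-trimethyl-11-methylidene-1-oxacyclotetradeca-7,12-diene-2,4-dione | C=C1/C=C(/C)[C@H](CC)OC(=O)[C@H](C)C(=O)[C@](O)(CO)C/C(OC)=C\[C@@H](C)C1 | target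

**Totals**

Total step count: 25. Longest linear sequence: 20 steps (steps 1–13 and 19–25); steps 14–18 are a five-step side branch to the C3–C6 phosphine oxide.

**Steps most likely to fail**

Step 19. What may go wrong: weak or adverse diastereoselection in the carbonyl addition, so that mostly the adducts that eliminate to the 6Z enol ether form. The fallback sets out from 22 and 30 and returns at 32. The addition is run as in step 19 without separation to give the unseparated adduct mixture F1. Dess–Martin oxidation then gives the β-keto phosphine oxide F2, which erases the C7 centre. Reduction with Zn(BH4)2 in Et2O at −78 °C is run under chelation control: with zinc bridging the C7 carbonyl and either the C6 methoxy or the phosphoryl oxygen, hydride should enter so that each C6 epimer gives the relative configuration of 32. The propanoate is not reduced under these conditions.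

Step 23. What may go wrong: attack of the amide base on the aldehyde, intermolecular condensation, or silyl migration to the new potassium alkoxide before the quench. The fallback sets out from 33 and returns at 36. i-Bu2AlH in CH2Cl2 at −78 °C removes the propanoate to give the C13 alcohol F3. 2-Bromopropanoyl bromide and pyridine give the C13 2-bromopropanoate F4. HF·pyridine buffered with pyridine frees the C3 primary alcohol F5, and Parikh–Doering oxidation gives the bromo ester aldehyde F6. SmI2 in THF under high dilution then closes the ring by an intramolecular Reformatsky reaction, the neutral samarium enolate adding to the C3 aldehyde to give 36.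

Step 17. What may go wrong: slow ring opening of the hindered 2,2-disubstituted epoxide by the bulky carbanion, or Lewis-acid-induced rearrangement of the epoxide. The fallback sets out from 26 and returns at 30. Vinylmagnesium bromide with catalytic CuI opens the epoxide at CH2 to give the tertiary homoallylic alcohol F7, and Et3SiOTf with 2,6-lutidine gives the bis(triethylsilyl) ether F8. Ozonolysis with PPh3 work-up gives the aldehyde F9. MeOSiMe3 with catalytic Me3SiOTf at −78 °C gives the dimethyl acetal F10. Ph2PCl then converts the acetal into the α-methoxy phosphine oxide 30 by an Arbuzov-type reaction with loss of chloromethane.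

**Further compounds**

F1 | step 19 | unseparated C6/C7 diastereomers of the C3–C13 β-hydroxy phosphine oxide (constitution of 32) | CC[Si](CC)(CC)OC[C@](O[Si](CC)(CC)CC)(CO[Si](c1ccccc1)(c1ccccc1)C(C)(C)C)CC(OC)(P(=O)(c1ccccc1)c1ccccc1)C(O)[C@@H](C)CC(=C)/C=C(/C)[C@H](CC)OC(=O)CC
F2 | step 19 | C3–C13 β-keto phosphine oxide (C7 ketone, both C6 epimers) | CC[Si](CC)(CC)OC[C@](O[Si](CC)(CC)CC)(CO[Si](c1ccccc1)(c1ccccc1)C(C)(C)C)CC(OC)(P(=O)(c1ccccc1)c1ccccc1)C(=O)[C@@H](C)CC(=C)/C=C(/C)[C@H](CC)OC(=O)CC
F3 | step 23 | C13 alcohol of the C3–C13 enol ether (33 without the propanoyl group) | CC[Si](CC)(CC)OC[C@](O[Si](CC)(CC)CC)(CO[Si](c1ccccc1)(c1ccccc1)C(C)(C)C)C/C(OC)=C\[C@@H](C)CC(=C)/C=C(/C)[C@H](CC)O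
F4 | step 23 | C13 2-bromopropanoate of F3 (both epimers at the bromine-bearing carbon) | CC[Si](CC)(CC)OC[C@](O[Si](CC)(CC)CC)(CO[Si](c1ccccc1)(c1ccccc1)C(C)(C)C)C/C(OC)=C\[C@@H](C)CC(=C)/C=C(/C)[C@H](CC)OC(=O)C(C)Br
F5 | step 23 | C3 primary alcohol of F4 | OC[C@](O[Si](CC)(CC)CC)(CO[Si](c1ccccc1)(c1ccccc1)C(C)(C)C)C/C(OC)=C\[C@@H](C)CC(=C)/C=C(/C)[C@H](CC)OC(=O)C(C)Br
F6 | step 23 | C3 aldehyde bearing the C13 2-bromopropanoate | O=C[C@](O[Si](CC)(CC)CC)(CO[Si](c1ccccc1)(c1ccccc1)C(C)(C)C)C/C(OC)=C\[C@@H](C)CC(=C)/C=C(/C)[C@H](CC)OC(=O)C(C)Br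
F7 | step 17 | (2S)-1-{[tert-butyl(diphenyl)silyl]oxy}-2-{[(triethylsilyl)oxy]methyl}pent-4-en-2-ol | CC[Si](CC)(CC)OC[C@](O)(CO[Si](c1ccccc1)(c1ccccc1)C(C)(C)C)CC=C
F8 | step 17 | O-triethylsilyl ether of F7 | CC[Si](CC)(CC)OC[C@](O[Si](CC)(CC)CC)(CO[Si](c1ccccc1)(c1ccccc1)C(C)(C)C)CC=C
F9 | step 17 | (3S)-4-{[tert-butyl(diphenyl)silyl]oxy}-3-[(triethylsilyl)oxy]-3-{[(triethylsilyl)oxy]methyl}butanal | CC[Si](CC)(CC)OC[C@](O[Si](CC)(CC)CC)(CO[Si](c1ccccc1)(c1ccccc1)C(C)(C)C)CC=O
F10 | step 17 | dimethyl acetal of F9 | CC[Si](CC)(CC)OC[C@](O[Si](CC)(CC)CC)(CO[Si](c1ccccc1)(c1ccccc1)C(C)(C)C)CC(OC)OC
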